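**Remark on the chemistry:** the target has no stereogenic centre, so "single enantiomer" is taken to mean the (2E,6E) olefin geometry shown; both E-alkenes are bought with (2E,6E)-farnesol and are never touched.

**Retrosynthetic overview**
1. Target 21 = 4-hydroxy-5-(alkyloxy)-6-methoxyphthalide; the last operation only unmasks the C4–OH (MOM ether 20).
2. Key disconnection: both aryl–carbon bonds of the lactone (C7a–C1 and C3a–C3) plus C1–O2 are made at once by a three-component aryne annulation of aryne 18 with tert-butyl isocyanide (C1) and formaldehyde (C3, O2). The furanone is the only ring formed; the benzene ring is bought.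
3. Enabling feature: the lactone carbons C1 (C=O) and C3 (CH2) sit on the adjacent benzene carbons C7a and C3a, which are the two carbons of an aryne. The oxygen on C4, next to C3a, polarises that aryne so the isocyanide adds at C7a and the C3a anion takes formaldehyde.
4. Aryne precursor 17 = o-silylaryl triflate from 5-hydroxyvanillin (para-selective benzylation, ortho-bromination, Dakin oxidation, retro-Brook/triflation, debenzylation), joined to the side chain by Mitsunobu etherification.
5. Side chain 16 from (2E,6E)-farnesol: terminal bromohydrin, radical debromination, tertiary acetylation, selective primary deacetylation.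

Key step: step 13

**Route**

Step 1
Reactants: 1 5-hydroxyvanillin (3,4-dihydroxy-5-methoxybenzaldehyde)
Product: 2 4-(benzyloxy)-3-hydroxy-5-methoxybenzaldehyde
Conditions: BnBr (1.0 equiv), Li2CO3, DMF, 45 °C
Reagents that add atoms: benzyl bromide, BrCc1ccccc1
Why: The 4-OH para to the formyl group is the more acidic phenol, so a weak base should form and alkylate only that phenoxide (regioselective Williamson etherification, as known for 3,4-dihydroxybenzaldehydes).

Step 2
Reactants: 2 4-(benzyloxy)-3-hydroxy-5-methoxybenzaldehyde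
Product: 3 4-(benzyloxy)-2-bromo-3-hydroxy-5-methoxybenzaldehyde
Conditions: Br2 (1.05 equiv), NaOAc, Fe powder (cat.), AcOH, rt
Reagents that add atoms: bromine, BrBr
Why: Electrophilic aromatic bromination should go ortho to the free phenol at C2 (also para to the 5-OMe), as in the bromination of isovanillin to its 2-bromo derivative, while C6 is shielded by CHO and the in-plane OMe.

Step 3
Reactants: 3 4-(benzyloxy)-2-bromo-3-hydroxy-5-methoxybenzaldehyde
Product: 4 4-(benzyloxy)-2-bromo-5-methoxy-3-(methoxymethoxy)benzaldehyde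
Conditions: MOMCl, K2CO3, acetone, 0 °C to rt
Reagents that add atoms: chloromethyl methyl ether, COCCl
Why: Williamson-type O-alkylation of the phenoxide gives a MOM acetal that should survive organolithium, hydrogenolysis and fluoride and be removable last.

Step 4
Reactants: 4 4-(benzyloxy)-2-bromo-5-methoxy-3-(methoxymethoxy)benzaldehyde
Product: 6 4-(benzyloxy)-2-bromo-5-methoxy-3-(methoxymethoxy)phenol, via aryl formate 5 (not isolated)
Conditions: mCPBA, CH2Cl2, rt; then K2CO3 (cat.), MeOH, 0 °C
Reagents that add atoms: mCPBA, O=C(OO)c1cccc(Cl)c1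
Why: Dakin-type Baeyer–Villiger oxidation, in which the electron-rich aryl group (para-benzyloxy) migrates to give the aryl formate that mild methanolysis cleaves to the phenol.

Step 5
Reactants: 6 4-(benzyloxy)-2-bromo-5-methoxy-3-(methoxymethoxy)phenol
Product: 9 4-(benzyloxy)-5-methoxy-3-(methoxymethoxy)-2-(trimethylsilyl)phenyl trifluoromethanesulfonate, via aryl trimethylsilyl ether 7 (not isolated), via lithium 2-silylphenoxide 8 (not isolated)
Conditions: HMDS, THF, 70 °C, evaporate; n-BuLi, THF, −78 °C; Tf2O, −78 °C to rt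
Reagents that add atoms: hexamethyldisilazane, C[Si](C)(C)N[Si](C)(C)C; triflic anhydride, O=S(=O)(OS(=O)(=O)C(F)(F)F)C(F)(F)F
Why: O-silylation, bromine–lithium exchange with 1,3 O-to-C silyl shift (retro-Brook rearrangement) and triflation of the resulting phenoxide is the standard way from o-bromophenols to o-silylaryl triflates, and the exchange at −78 °C should outrun any attack on the benzyl or MOM ethers.

Step 6
Reactants: 9 4-(benzyloxy)-5-methoxy-3-(methoxymethoxy)-2-(trimethylsilyl)phenyl trifluoromethanesulfonate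
Product: 10 4-hydroxy-5-methoxy-3-(methoxymethoxy)-2-(trimethylsilyl)phenyl trifluoromethanesulfonate
Conditions: H2 (1 atm), 10% Pd/C, EtOAc, rt
Reagents that add atoms: none
Why: Hydrogenolysis of the benzyl aryl ether under neutral, base-free conditions should leave the aryl triflate, the aryl–silicon bond and the MOM acetal intact.

Step 7
Reactants: 11 (2E,6E)-farnesol
Product: 12 (2E,6E)-farnesyl acetate
Conditions: Ac2O, pyridine, DMAP (cat.), CH2Cl2, 0 °C to rt
Reagents that add atoms: acetic anhydride, CC(=O)OC(C)=O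
Why: Routine acylation of the primary allylic alcohol, which also deactivates the 2,3-alkene toward the electrophile of step 8.

Step 8
Reactants: 12 (2E,6E)-farnesyl acetate
Product: 13 (2E,6E)-10-bromo-11-hydroxy-3,7,11-trimethyldodeca-2,6-dien-1-yl acetate (racemic at C10)
Conditions: NBS (1.1 equiv), THF–H2O, 0 °C
Reagents that add atoms: N-bromosuccinimide, O=C1CCC(=O)N1Br; water, O
Why: Terminal-selective bromohydrin formation of polyprenyl acetates in aqueous medium, with Markovnikov opening of the bromonium ion by water at the tertiary carbon; the CHBr centre is racemic and is erased in step 9.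

Step 9
Reactants: 13 (2E,6E)-10-bromo-11-hydroxy-3,7,11-trimethyldodeca-2,6-dien-1-yl acetate
Product: 14 (2E,6E)-11-hydroxy-3,7,11-trimethyldodeca-2,6-dien-1-yl acetate
Conditions: Bu3SnH, AIBN (cat.), toluene, 80 °C
Reagents that add atoms: none
Why: Radical chain reduction of the secondary bromide, whose C10 radical has only unfavourable 4-exo or 5-endo closures onto the 6,7-alkene and should therefore simply abstract hydrogen.

Step 10
Reactants: 14 (2E,6E)-11-hydroxy-3,7,11-trimethyldodeca-2,6-dien-1-yl acetate
Product: 15 (2E,6E)-3,7,11-trimethyldodeca-2,6-diene-1,11-diyl diacetate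
Conditions: Ac2O, Et3N, DMAP, CH2Cl2, rt to 40 °C
Reagents that add atoms: acetic anhydride, CC(=O)OC(C)=O
Why: DMAP-catalysed acyl transfer (Steglich-type acylation) is the standard method for acetylating tertiary alcohols without elimination.

Step 11
Reactants: 15 (2E,6E)-3,7,11-trimethyldodeca-2,6-diene-1,11-diyl diacetate
Product: 16 (6E,10E)-12-hydroxy-2,6,10-trimethyldodeca-6,10-dien-2-yl acetate
Conditions: K2CO3 (cat.), MeOH, 0 °C
Reagents that add atoms: none
Why: Base-catalysed transesterification (Zemplén-type) should remove the unhindered primary allylic acetate far faster than the hindered tertiary acetate.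

Step 12
Reactants: 10 4-hydroxy-5-methoxy-3-(methoxymethoxy)-2-(trimethylsilyl)phenyl trifluoromethanesulfonate; 16 (6E,10E)-12-hydroxy-2,6,10-trimethyldodeca-6,10-dien-2-yl acetate
Product: 17 4-{[(2E,6E)-11-acetoxy-3,7,11-trimethyldodeca-2,6-dien-1-yl]oxy}-5-methoxy-3-(methoxymethoxy)-2-(trimethylsilyl)phenyl trifluoromethanesulfonate
Conditions: PPh3, DIAD, THF, 0 °C to rt
Reagents that add atoms: none
Why: Mitsunobu etherification of an acidic phenol (para-triflyloxy) with a primary allylic alcohol proceeds by SN2 at C1, keeps the E-alkene, and uses no base or fluoride that could trigger the silyl triflate.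

Step 13
Reactants: 17 4-{[(2E,6E)-11-acetoxy-3,7,11-trimethyldodeca-2,6-dien-1-yl]oxy}-5-methoxy-3-(methoxymethoxy)-2-(trimethylsilyl)phenyl trifluoromethanesulfonate
Product: 20 5-{[(2E,6E)-11-acetoxy-3,7,11-trimethyldodeca-2,6-dien-1-yl]oxy}-6-methoxy-4-(methoxymethoxy)isobenzofuran-1(3H)-one, via aryne 18 (not isolated), via N-tert-butyl iminolactone 19 (not isolated)
Conditions: t-BuNC (3 equiv), (CH2O)n (5 equiv), KF, 18-crown-6, THF, 0 °C to rt; then 1 M aq. HCl, THF, 0 °C
Reagents that add atoms: tert-butyl isocyanide, CC(C)(C)[N+]#[C-]; formaldehyde (from paraformaldehyde), C=O; water, O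
Why: Fluoride removes the silyl group and triflate leaves to give aryne 18; the isocyanide carbon adds at C7a, the resulting C3a aryl anion adds to formaldehyde, and the alkoxide closes onto the nitrilium carbon to give iminolactone 19, which dilute acid hydrolyses to lactone 20 with loss of tert-butylamine. The closest known reaction is the aryne–isocyanide–aldehyde three-component coupling to benzo-fused iminofurans, used here with formaldehyde as the aldehyde, followed by ordinary acidic imidate-to-lactone hydrolysis. The furanone ring closes by 5-exo-dig attack of the oxygen on the nitrilium carbon, so C7a–C1, C3a–C3 and O2–C1 are all made in this operation, and no stereocentre is created. The step needs regioselective addition across the aryne, which the C4–OMOM group secures as in 3-alkoxyarynes: the nucleophile attacks the distal C7a and the charge develops at C3a beside the inductively withdrawing oxygen. Chemoselectivity should come from excess isocyanide and formaldehyde with slow aryne release at 0 °C, and the chain alkenes hang from C5 (meta/para to the aryne carbons) and cannot reach the aryne intramolecularly.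

Step 14
Reactants: 20 5-{[(2E,6E)-11-acetoxy-3,7,11-trimethyldodeca-2,6-dien-1-yl]oxy}-6-methoxy-4-(methoxymethoxy)isobenzofuran-1(3H)-one
Product: 21 Farnesylemefuranone F, 5-{[(2E,6E)-11-acetoxy-3,7,11-trimethyldodeca-2,6-dien-1-yl]oxy}-4-hydroxy-6-methoxyisobenzofuran-1(3H)-one
Conditions: conc. HCl (cat.), MeOH, 0 °C to rt
Reagents that add atoms: none
Why: Acid-catalysed transacetalisation of the aryl MOM ether to methanol should be faster under dilute, cold conditions than ionisation of the allylic aryl ether or solvolysis of the tertiary acetate, and the lactone re-closes if opened.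

**Compound list**
1 | 5-hydroxyvanillin (3,4-dihydroxy-5-methoxybenzaldehyde) | COc1cc(C=O)cc(O)c1O | starting material
2 | 4-(benzyloxy)-3-hydroxy-5-methoxybenzaldehyde | COc1cc(C=O)cc(O)c1OCc1ccccc1 | intermediate
3 | 4-(benzyloxy)-2-bromo-3-hydroxy-5-methoxybenzaldehyde | COc1cc(C=O)c(Br)c(O)c1OCc1ccccc1 | intermediate
4 | 4-(benzyloxy)-2-bromo-5-methoxy-3-(methoxymethoxy)benzaldehyde | COCOc1c(Br)c(C=O)cc(OC)c1OCc1ccccc1 | intermediate
5 | 4-(benzyloxy)-2-bromo-5-methoxy-3-(methoxymethoxy)phenyl formate (formed in the flask) | COCOc1c(Br)c(OC=O)cc(OC)c1OCc1ccccc1 | intermediate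
6 | 4-(benzyloxy)-2-bromo-5-methoxy-3-(methoxymethoxy)phenol | COCOc1c(Br)c(O)cc(OC)c1OCc1ccccc1 | intermediate
7 | [4-(benzyloxy)-2-bromo-5-methoxy-3-(methoxymethoxy)phenoxy]trimethylsilane (formed in the flask) | COCOc1c(Br)c(O[Si](C)(C)C)cc(OC)c1OCc1ccccc1 | intermediate
8 | lithium 4-(benzyloxy)-5-methoxy-3-(methoxymethoxy)-2-(trimethylsilyl)phenolate (formed in the flask) | COCOc1c([Si](C)(C)C)c([O-])cc(OC)c1OCc1ccccc1.[Li+] | intermediate
9 | 4-(benzyloxy)-5-methoxy-3-(methoxymethoxy)-2-(trimethylsilyl)phenyl trifluoromethanesulfonate | COCOc1c([Si](C)(C)C)c(OS(=O)(=O)C(F)(F)F)cc(OC)c1OCc1ccccc1 | intermediate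
10 | 4-hydroxy-5-methoxy-3-(methoxymethoxy)-2-(trimethylsilyl)phenyl trifluoromethanesulfonate | COCOc1c([Si](C)(C)C)c(OS(=O)(=O)C(F)(F)F)cc(OC)c1O | intermediate
11 | (2E,6E)-farnesol | CC(C)=CCC/C(C)=C/CC/C(C)=C/CO | starting material
12 | (2E,6E)-farnesyl acetate | CC(C)=CCC/C(C)=C/CC/C(C)=C/COC(C)=O | intermediate
13 | (2E,6E)-10-bromo-11-hydroxy-3,7,11-trimethyldodeca-2,6-dien-1-yl acetate (racemic at C10) | CC(C)(O)C(Br)CC/C(C)=C/CC/C(C)=C/COC(C)=O | intermediate
14 | (2E,6E)-11-hydroxy-3,7,11-trimethyldodeca-2,6-dien-1-yl acetate | CC(C)(O)CCC/C(C)=C/CC/C(C)=C/COC(C)=O | intermediate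
15 | (2E,6E)-3,7,11-trimethyldodeca-2,6-diene-1,11-diyl diacetate | CC(=O)OC(C)(C)CCC/C(C)=C/CC/C(C)=C/COC(C)=O | intermediate
16 | (6E,10E)-12-hydroxy-2,6,10-trimethyldodeca-6,10-dien-2-yl acetate | CC(=O)OC(C)(C)CCC/C(C)=C/CC/C(C)=C/CO | intermediate
17 | 4-{[(2E,6E)-11-acetoxy-3,7,11-trimethyldodeca-2,6-dien-1-yl]oxy}-5-methoxy-3-(methoxymethoxy)-2-(trimethylsilyl)phenyl trifluoromethanesulfonate | COCOc1c([Si](C)(C)C)c(OS(=O)(=O)C(F)(F)F)cc(OC)c1OC/C=C(\C)CC/C=C(\C)CCCC(C)(C)OC(C)=O | intermediate
18 | 4-{[(2E,6E)-11-acetoxy-3,7,11-trimethyldodeca-2,6-dien-1-yl]oxy}-5-methoxy-3-(methoxymethoxy)-1,2-didehydrobenzene (aryne, formed in the flask) | COCOC1=C(OC/C=C(\C)CC/C=C(\C)CCCC(C)(C)OC(C)=O)C(OC)=CC#C1 | intermediate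
19 | N-tert-butyl-5-{[(2E,6E)-11-acetoxy-3,7,11-trimethyldodeca-2,6-dien-1-yl]oxy}-6-methoxy-4-(methoxymethoxy)isobenzofuran-1(3H)-imine (C=N geometry not assigned, formed in the flask) | COCOc1c2c(cc(OC)c1OC/C=C(\C)CC/C=C(\C)CCCC(C)(C)OC(C)=O)C(=NC(C)(C)C)OC2 | intermediate
20 | 5-{[(2E,6E)-11-acetoxy-3,7,11-trimethyldodeca-2,6-dien-1-yl]oxy}-6-methoxy-4-(methoxymethoxy)isobenzofuran-1(3H)-one | COCOc1c2c(cc(OC)c1OC/C=C(\C)CC/C=C(\C)CCCC(C)(C)OC(C)=O)C(=O)OC2 | intermediate
21 | Farnesylemefuranone F | COc1cc2c(c(O)c1OC/C=C(\C)CC/C=C(\C)CCCC(C)(C)OC(C)=O)COC2=O | target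

**Step count and risks**
Total steps: 14. Longest linear sequence: 9 steps (1–6, 12–14) from 5-hydroxyvanillin; the side chain takes 5 steps (7–11) before the union in step 12.

Steps most likely to fail:

1. Step 13. Release of monomeric formaldehyde may be too slow, so the aryl anion/nitrilium zwitterion is protonated (amide pathway) or the aryne is consumed by intermolecular ene reaction with the olefinic chain. Fallback, from 4 and returning at 20: Pinnick oxidation (NaClO2, NaH2PO4, 2-methyl-2-butene) should give 4-(benzyloxy)-2-bromo-5-methoxy-3-(methoxymethoxy)benzoic acid F1. MeI/K2CO3 in DMF then gives methyl 4-(benzyloxy)-2-bromo-5-methoxy-3-(methoxymethoxy)benzoate F2. Stille hydroxymethylation with Bu3SnCH2OH and Pd(PPh3)4 in dioxane at 100 °C, with spontaneous lactonisation, gives 5-(benzyloxy)-6-methoxy-4-(methoxymethoxy)isobenzofuran-1(3H)-one F3. Hydrogenolysis (H2, Pd/C, EtOAc) gives 5-hydroxy-6-methoxy-4-(methoxymethoxy)isobenzofuran-1(3H)-one F4, and Mitsunobu etherification of F4 with 16 (PPh3, DIAD) gives 20.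

2. Step 2. Bromination may partly occur para to the phenol (C6) or proceed to dibromination, which would put the aryne at the wrong ring bond. Fallback, from 2 and returning at 4: MOMCl/K2CO3 should give 4-(benzyloxy)-3-methoxy-5-(methoxymethoxy)benzaldehyde F5. In-situ α-amino alkoxide formation with lithium N,N,N′-trimethylethylenediamide (THF, −20 °C), ortho-lithiation with n-BuLi at the position flanked by the amino alkoxide and the strongly coordinating OMOM group, and quench with BrCCl2CCl2Br at −78 °C then gives 4 after aqueous work-up. Regiocontrol here comes from coordination-directed metalation, not from electrophilic substitution.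

3. Step 14. Protic acid may ionise the allylic aryl ether or solvolyse the tertiary acetate before the MOM acetal is fully cleaved. Fallback, from 20 and returning at 21: non-protic transprotection with TESOTf/2,2′-bipyridyl in CH2Cl2 at 0 °C should convert the aryl MOM ether directly into 5-{[(2E,6E)-11-acetoxy-3,7,11-trimethyldodeca-2,6-dien-1-yl]oxy}-6-methoxy-4-(triethylsilyloxy)isobenzofuran-1(3H)-one F6. Buffered desilylation (TBAF/AcOH, THF, 0 °C) then gives 21.

**Further compounds**
F1 | step 13 | 4-(benzyloxy)-2-bromo-5-methoxy-3-(methoxymethoxy)benzoic acid | COCOc1c(Br)c(C(=O)O)cc(OC)c1OCc1ccccc1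
F2 | step 13 | methyl 4-(benzyloxy)-2-bromo-5-methoxy-3-(methoxymethoxy)benzoate | COCOc1c(Br)c(C(=O)OC)cc(OC)c1OCc1ccccc1
F3 | step 13 | 5-(benzyloxy)-6-methoxy-4-(methoxymethoxy)isobenzofuran-1(3H)-one | COCOc1c2c(cc(OC)c1OCc1ccccc1)C(=O)OC2
F4 | step 13 | 5-hydroxy-6-methoxy-4-(methoxymethoxy)isobenzofuran-1(3H)-one | COCOc1c2c(cc(OC)c1O)C(=O)OC2
F5 | step 2 | 4-(benzyloxy)-3-methoxy-5-(methoxymethoxy)benzaldehyde | COCOc1cc(C=O)cc(OC)c1OCc1ccccc1
F6 | step 14 | 5-{[(2E,6E)-11-acetoxy-3,7,11-trimethyldodeca-2,6-dien-1-yl]oxy}-6-methoxy-4-(triethylsilyloxy)isobenzofuran-1(3H)-one | CC[Si](CC)(CC)Oc1c2c(cc(OC)c1OC/C=C(\C)CC/C=C(\C)CCCC(C)(C)OC(C)=O)C(=O)OC2
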